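Atom labels used below: ring A is the dihydropyran fused to quinolinone unit A, ring B is the gem-dimethyl dihydropyran fused to quinolinone unit B. C-a is the ring A carbon bearing the 2-methylprop-1-enyl group, C-b is the ring-fusion carbon bound to CMe2, and C-c is the ring-fusion carbon bound to the ring A oxygen and to C3 of quinolinone unit B. The target is S at C-a, S at C-b and R at C-c, with H at C-b and C-c syn and the isobutenyl group on the same face as these two hydrogens.

Assumption: the (R)-configured acid of step 3 is taken to give the (S,S,R) dimer; this cannot be predicted for a new reaction, and if the antipode forms the equally available (S)-acid is used in the same way.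

**Retrosynthetic overview**

1. The two benzo rings are bought with 2,3-dimethoxyaniline 1; N-methylation through hemiaminal ether 2 gives N-methylaniline 3.
2. Pyridone ring (first ring formed): 3 and Meldrum's acid 4 give malonamic acid 5, which closes by Friedel–Crafts acylation to quinolinone 6.
3. Key disconnection: two molecules of 6 and two of 3-methylbut-2-enal 7 carry all atoms of the target. Oxatriene 8 closes to pyranoquinolinone 9 (ring B, O–CMe2 bond), and a second 8 adds across C3=C4 of 9 (ring A, C-a–C-b and O–C-c bonds) to give 10.
4. Ring order: benzo (bought), pyridone (step 2), then pyran ring B and pyran ring A in the same flask (step 3); all three stereocentres arise in the closure of ring A.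

**Route**

Step 1
Reactants: 1 2,3-dimethoxyaniline
Product: 3 2,3-dimethoxy-N-methylaniline, via N-(methoxymethyl)-2,3-dimethoxyaniline 2 (not isolated)
Conditions: (CH2O)n (1.5 equiv), NaOMe (5 equiv), MeOH, 23 °C, 16 h; then NaBH4 (1.5 equiv), 65 °C, 1 h
Reagents that add atoms: paraformaldehyde (formaldehyde unit), C=O
Why: Reductive amination in which the aniline is first fully converted into the N-methoxymethyl hemiaminal ether and only then reduced by hydride through the N-methylene imine, so the reaction stops at the secondary amine; no stereocentre is formed.

Step 2
Reactants: 3 2,3-dimethoxy-N-methylaniline; 4 Meldrum's acid (2,2-dimethyl-1,3-dioxane-4,6-dione)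
Product: 6 4-hydroxy-7,8-dimethoxy-1-methylquinolin-2(1H)-one, via N-(2,3-dimethoxyphenyl)-N-methylmalonamic acid 5 (not isolated)
Conditions: toluene, 110 °C, 4 h; evaporate; P2O5/MeSO3H (7.7 wt %, Eaton's reagent), 70 °C, 3 h; pour onto ice
Reagents that add atoms: none
Why: Aminolysis of Meldrum's acid (loss of acetone) gives the malonamic acid, which closes by intramolecular Friedel–Crafts acylation at the only free position ortho to nitrogen, a position para to a methoxy group, so the 7,8-dimethoxy pattern is fixed; no stereocentre is formed.

Step 3
Reactants: 6 4-hydroxy-7,8-dimethoxy-1-methylquinolin-2(1H)-one (2 equiv); 7 3-methylbut-2-enal (2.2 equiv)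
Product: 10 (S,S,R)-dimer (target), via alkylidenequinolinedione 8 (not isolated), via veprisine 9 (not isolated)
Conditions: (R)-3,3'-bis(2,4,6-triisopropylphenyl)-1,1'-binaphthyl-2,2'-diyl N-triflylphosphoramide (10 mol %), 5 Å molecular sieves, CHCl3 (0.5 M in 6), 23 °C, 12 h, then 45 °C, 48 h
Reagents that add atoms: none
Why: Proposed new method: the strong chiral acid first catalyses the known Knoevenagel condensation/oxa-6π electrocyclisation (formal [3+3]) of 6 and 7, which closes ring B and gives 9; because 9 is a cyclic tertiary-allylic vinylogous ester, carbonyl protonation and C–O heterolysis re-open a small part of it to the O-protonated form of 8 (a 4-hydroxyquinolinone-substituted allyl cation) held as a contact ion pair whose phosphoramide anion is hydrogen-bonded to the 4-OH and shields one face of C-a; the nucleophilic C3 of the C3=C4 bond of a second molecule of 9 attacks C-a on the open face and the 4-OH closes on the resulting C4 oxocarbenium (inverse-electron-demand oxa-[4+2], closing ring A), so that suprafacial addition to the ring-locked Z-alkene gives the cis fusion (H at C-b and C-c syn), exo approach of the gem-dimethylpyran to the isobutenyl-outside cation places the isobutenyl group anti to ring B, and the catalyst fixes the absolute sense; the closest known reaction types are chiral phosphoric acid-catalysed [4+2] cycloadditions of ortho-quinone methides generated in situ with electron-rich styrenes and the acid-catalysed formal [3+3] synthesis of pyranoquinolinones from 4-hydroxyquinolinones and enals, and water is the only co-product.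

**Compound list**

1 | 2,3-dimethoxyaniline | Nc1cccc(OC)c1OC | starting material
2 | N-(methoxymethyl)-2,3-dimethoxyaniline (not isolated) | COCNc1cccc(OC)c1OC | intermediate
3 | 2,3-dimethoxy-N-methylaniline | CNc1cccc(OC)c1OC | intermediate
4 | Meldrum's acid (2,2-dimethyl-1,3-dioxane-4,6-dione) | CC1(C)OC(=O)CC(=O)O1 | starting material
5 | N-(2,3-dimethoxyphenyl)-N-methylmalonamic acid, i.e. 3-[(2,3-dimethoxyphenyl)(methyl)amino]-3-oxopropanoic acid (not isolated) | CN(C(=O)CC(=O)O)c1cccc(OC)c1OC | intermediate
6 | 4-hydroxy-7,8-dimethoxy-1-methylquinolin-2(1H)-one | COc1ccc2c(O)cc(=O)n(C)c2c1OC | intermediate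
7 | 3-methylbut-2-enal | CC(C)=CC=O | starting material
8 | 7,8-dimethoxy-1-methyl-3-(3-methylbut-2-en-1-ylidene)quinoline-2,4(1H,3H)-dione; interconverting E/Z mixture at the exocyclic C=C, present in the flask mainly as its O-protonated ion pair (not isolated) | COc1ccc2c(c1OC)N(C)C(=O)C(=CC=C(C)C)C2=O | intermediate
9 | veprisine, 7,8-dimethoxy-2,2,6-trimethyl-2,6-dihydro-5H-pyrano[3,2-c]quinolin-5-one (not isolated) | COc1ccc2c3OC(C)(C)C=Cc3c(=O)n(C)c2c1OC | intermediate
10 | hexacyclic dimer: ring A is the 3,4-dihydro-2H-pyrano[3,2-c]quinolin-5(6H)-one of unit A (7,8-dimethoxy-6-methyl) bearing 2-methylprop-1-enyl at C4 (C-a, S); its C3 (C-b, S) and C2 (C-c, R) are C3 and C4 of the 2,2-dimethyl-3,4-dihydro-2H-pyrano[3,2-c]quinolin-5(6H)-one of unit B (7,8-dimethoxy-6-methyl); cis ring fusion, isobutenyl syn to H at C-b and C-c | COc1ccc2c3c(c(=O)n(C)c2c1OC)[C@@H](C=C(C)C)[C@H]1[C@@H](O3)c2c(c3ccc(OC)c(OC)c3n(C)c2=O)OC1(C)C | target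

**Step count**

Total steps: 3. Longest linear sequence: 3 (1 → 3 → 6 → 10).

**Steps most likely to fail, with fallbacks**

Step 3 (highest risk). Four things can go wrong:
- 9 is the resting state, and its acid-mediated re-opening may be too slow.
- Facial and exo/endo control in a contact ion pair, without a second hydrogen-bond contact to the nucleophile, may be modest.
- The ring A closure is reversible under acid, so prolonged reaction can erode the ee.
- Cationic coupling of two molecules of 9 through C4 can compete.

Fallback, setting out from 6 and coming back at 10: 6 and 7 are condensed in pyridine with MgSO4 at 115 °C and veprisine 9 is isolated. 9 is then dimerised with an achiral acid, (PhO)2P(O)OH (10 mol %) in CHCl3 at 45 °C, to the racemic dimer F1. Preparative supercritical-fluid chromatography on an amylose tris(3,5-dimethylphenylcarbamate) phase separates 10 from its enantiomer and from any diastereomer, and recovered 9 is recycled. This replaces catalyst control by resolution.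

Step 2. The hindered N-methyl, ortho-methoxy aniline may acylate slowly, 5 can decarboxylate to the acetanilide on heating, and the strong acid can partly cleave the methyl ether next to nitrogen.

Fallback, setting out from 3 and coming back at 6: 3 is heated neat with bis(2,4,6-trichlorophenyl) malonate at 200 °C. N-acylation gives 2,4,6-trichlorophenyl 3-[(2,3-dimethoxyphenyl)(methyl)amino]-3-oxopropanoate F2, which loses a second molecule of trichlorophenol to an acylketene that cyclises onto the ring thermally. This is a neutral pericyclic closure in place of the acid-mediated Friedel–Crafts acylation.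

Step 1. Incomplete hemiaminal ether formation leaves 1, and some N,N-dimethylaniline can form; both are hard to separate from 3.

Fallback, setting out from 1 and coming back at 3: 1 is formylated with HCO2H in toluene at 110 °C with a water separator to N-(2,3-dimethoxyphenyl)formamide F3, which is reduced with LiAlH4 in THF at 66 °C. Acylation followed by reduction makes a second methylation impossible.

**Further compounds**

F1 | step 3 | racemic dimer, 1:1 mixture of 10 and its enantiomer | COc1ccc2c3c(c(=O)n(C)c2c1OC)[C@@H](C=C(C)C)[C@H]1[C@@H](O3)c2c(c3ccc(OC)c(OC)c3n(C)c2=O)OC1(C)C.COc1ccc2c3c(c(=O)n(C)c2c1OC)[C@H](C=C(C)C)[C@@H]1[C@H](O3)c2c(c3ccc(OC)c(OC)c3n(C)c2=O)OC1(C)C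
F2 | step 2 | 2,4,6-trichlorophenyl 3-[(2,3-dimethoxyphenyl)(methyl)amino]-3-oxopropanoate | CN(C(=O)CC(=O)Oc1c(Cl)cc(Cl)cc1Cl)c1cccc(OC)c1OC
F3 | step 1 | N-(2,3-dimethoxyphenyl)formamide | O=CNc1cccc(OC)c1OC
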